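**Retrosynthetic overview**

1. The ketone comes from oxidation of a homoallylic alcohol, itself made by α-selective carbonyl allylation of a lactone–oxolane aldehyde (fragment A) with an (E)-allylbarium reagent carrying the furan (fragment B); this forms the bond between the future ketone carbon and its allylic CH2.
2. Fragment A: the γ-lactone comes from Wittig two-carbon extension, hydrogenation and lactonisation of an α-hydroxy aldehyde; the oxolane comes from 5-exo opening of a Sharpless epoxide by a tertiary alcohol.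
3. All three stereocentres come from two Sharpless epoxidations on the geraniol skeleton: D-tartrate for the quaternary oxolane carbon, L-tartrate for the ring CH and the lactone carbon.
4. Fragment B: furan-3-carbaldehyde, then HWE, conjugate reduction, E-selective Wittig, reduction and chlorination.
5. Ring order: the furan is bought, the oxolane ring is closed first, the lactone second; no ring is formed after the coupling.

Assumption: ylides, the phosphonate, tartrates and all other reagents are bought; they are given with SMILES on the reagent line and carry no compound number.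

**Route**

Step 1
Reactants: 1 geraniol
Product: 2 [(2R,3R)-3-methyl-3-(4-methylpent-3-en-1-yl)oxiran-2-yl]methanol
Conditions: Ti(OiPr)4 (5 mol%), D-(−)-diethyl tartrate (7 mol%), t-BuOOH, 4 Å MS, CH2Cl2, −20 °C
Reagents that add atoms: tert-butyl hydroperoxide CC(C)(C)OO
Why: Katsuki–Sharpless asymmetric epoxidation touches only the allylic alkene, and the D-(−)-tartrate ligand gives the (2R,3R) epoxide, which fixes the future quaternary oxolane carbon as R.

Step 2
Reactants: 2 [(2R,3R)-3-methyl-3-(4-methylpent-3-en-1-yl)oxiran-2-yl]methanol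
Product: 3 (3R)-3,7-dimethyloct-6-ene-1,3-diol
Conditions: NaAlH2(OCH2CH2OMe)2, THF, 0 °C → rt; aq. potassium sodium tartrate
Reagents that add atoms: none
Why: Hydroxyl-directed hydride opening of a 2,3-epoxy alcohol delivers hydride to C-2 and leaves the C-3–O bond untouched, so the tertiary carbinol keeps the R configuration.

Step 3
Reactants: 3 (3R)-3,7-dimethyloct-6-ene-1,3-diol
Product: 4 (3R)-1-[(tert-butyldiphenylsilyl)oxy]-3,7-dimethyloct-6-en-3-ol
Conditions: TBDPSCl, imidazole, CH2Cl2, 0 °C → rt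
Reagents that add atoms: tert-butyl(chloro)diphenylsilane CC(C)(C)[Si](Cl)(c1ccccc1)c1ccccc1
Why: Chemoselective silylation: the bulky silyl chloride reacts only with the primary hydroxyl and leaves the tertiary one free for the later ring closure.

Step 4
Reactants: 4 (3R)-1-[(tert-butyldiphenylsilyl)oxy]-3,7-dimethyloct-6-en-3-ol
Product: 5 (2E,6R)-8-[(tert-butyldiphenylsilyl)oxy]-2,6-dimethyloct-2-ene-1,6-diol
Conditions: SeO2 (0.3 equiv), t-BuOOH, salicylic acid (10 mol%), CH2Cl2, rt
Reagents that add atoms: selenium dioxide O=[Se]=O; tert-butyl hydroperoxide CC(C)(C)OO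
Why: Selenium dioxide allylic oxidation (ene reaction then [2,3]-sigmatropic shift) hydroxylates only the (E)-methyl group of the trisubstituted alkene and gives the (E)-allylic alcohol.

Step 5
Reactants: 5 (2E,6R)-8-[(tert-butyldiphenylsilyl)oxy]-2,6-dimethyloct-2-ene-1,6-diol
Product: 7 (2S)-2-[(2R,5R)-5-{2-[(tert-butyldiphenylsilyl)oxy]ethyl}-5-methyloxolan-2-yl]propane-1,2-diol, via epoxy alcohol 6 (not isolated)
Conditions: Ti(OiPr)4 (20 mol%), L-(+)-diethyl tartrate (25 mol%), t-BuOOH, 4 Å MS, CH2Cl2, −20 °C; then CSA (10 mol%), CH2Cl2, 0 °C → rt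
Reagents that add atoms: tert-butyl hydroperoxide CC(C)(C)OO
Why: Katsuki–Sharpless asymmetric epoxidation with L-(+)-tartrate sets the (2S,3S) epoxide by reagent control, and acid-catalysed 5-exo opening by the tertiary hydroxyl inverts the secondary epoxide carbon (ring CH becomes R) while the tertiary C–O bond is kept (carbinol carbon S).

Step 6
Reactants: 7 (2S)-2-[(2R,5R)-5-{2-[(tert-butyldiphenylsilyl)oxy]ethyl}-5-methyloxolan-2-yl]propane-1,2-diol
Product: 8 (2R)-2-[(2R,5R)-5-{2-[(tert-butyldiphenylsilyl)oxy]ethyl}-5-methyloxolan-2-yl]-2-hydroxypropanal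
Conditions: SO3·pyridine, DMSO, Et3N, CH2Cl2, 0 °C
Reagents that add atoms: none
Why: Parikh–Doering oxidation converts the primary alcohol into the aldehyde without glycol cleavage, and the fully substituted α-carbon cannot epimerise (the descriptor changes only because of CIP priorities).

Step 7
Reactants: 8 (2R)-2-[(2R,5R)-5-{2-[(tert-butyldiphenylsilyl)oxy]ethyl}-5-methyloxolan-2-yl]-2-hydroxypropanal
Product: 9 methyl (2E,4S)-4-[(2R,5R)-5-{2-[(tert-butyldiphenylsilyl)oxy]ethyl}-5-methyloxolan-2-yl]-4-hydroxypent-2-enoate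
Conditions: Ph3P=CHCO2Me, CH2Cl2, rt
Reagents that add atoms: methyl (triphenylphosphoranylidene)acetate COC(=O)C=P(c1ccccc1)(c1ccccc1)c1ccccc1
Why: Wittig olefination with a stabilised ylide gives the (E)-enoate and adds the last two lactone carbons; any Z isomer converges to the same lactone in the next step.

Step 8
Reactants: 9 methyl (2E,4S)-4-[(2R,5R)-5-{2-[(tert-butyldiphenylsilyl)oxy]ethyl}-5-methyloxolan-2-yl]-4-hydroxypent-2-enoate
Product: 11 (5S)-5-[(2R,5R)-5-{2-[(tert-butyldiphenylsilyl)oxy]ethyl}-5-methyloxolan-2-yl]-5-methyloxolan-2-one, via saturated hydroxy ester 10 (not isolated)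
Conditions: H2 (1 atm), Pd/C, EtOAc, rt; then PPTS (10 mol%), toluene, 80 °C
Reagents that add atoms: none
Why: Heterogeneous catalytic hydrogenation saturates the enoate, and acid-catalysed lactonisation (acyl substitution at the ester carbon) closes the γ-lactone with retention at the quaternary carbinol centre.

Step 9
Reactants: 11 (5S)-5-[(2R,5R)-5-{2-[(tert-butyldiphenylsilyl)oxy]ethyl}-5-methyloxolan-2-yl]-5-methyloxolan-2-one
Product: 12 (5S)-5-[(2R,5R)-5-(2-hydroxyethyl)-5-methyloxolan-2-yl]-5-methyloxolan-2-one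
Conditions: Bu4NF, AcOH, THF, 0 °C → rt
Reagents that add atoms: none
Why: Fluoride-mediated desilylation cleaves only the Si–O bond, and the acetic acid buffer protects the lactone.

Step 10
Reactants: 12 (5S)-5-[(2R,5R)-5-(2-hydroxyethyl)-5-methyloxolan-2-yl]-5-methyloxolan-2-one
Product: 13 2-[(2R,5R)-2-methyl-5-[(2S)-2-methyl-5-oxooxolan-2-yl]oxolan-2-yl]acetaldehyde
Conditions: Dess–Martin periodinane, NaHCO3, CH2Cl2, 0 °C → rt
Reagents that add atoms: none
Why: Dess–Martin oxidation gives the aldehyde under non-basic conditions, so the β-alkoxy aldehyde does not suffer retro-oxa-Michael ring opening.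

Step 11
Reactants: 14 furan-3-carbaldehyde
Product: 15 methyl (2E)-3-(furan-3-yl)prop-2-enoate
Conditions: (MeO)2P(O)CH2CO2Me, NaH, THF, 0 °C → rt
Reagents that add atoms: trimethyl phosphonoacetate COC(=O)CP(=O)(OC)OC
Why: Horner–Wadsworth–Emmons olefination of the aromatic aldehyde gives the (E)-acrylate.

Step 12
Reactants: 15 methyl (2E)-3-(furan-3-yl)prop-2-enoate
Product: 16 methyl 3-(furan-3-yl)propanoate
Conditions: NaBH4, NiCl2·6H2O (20 mol%), MeOH, 0 °C
Reagents that add atoms: none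
Why: Conjugate reduction by nickel boride formed in situ saturates only the enoate C=C and leaves the furan and the ester intact.

Step 13
Reactants: 16 methyl 3-(furan-3-yl)propanoate
Product: 17 3-(furan-3-yl)propanal
Conditions: i-Bu2AlH (1.05 equiv), CH2Cl2, −78 °C; MeOH then aq. potassium sodium tartrate
Reagents that add atoms: none
Why: Partial ester reduction by i-Bu2AlH at −78 °C stops at the tetrahedral aluminium hemiacetal, which releases the aldehyde on work-up.

Step 14
Reactants: 17 3-(furan-3-yl)propanal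
Product: 18 ethyl (2E)-5-(furan-3-yl)-2-methylpent-2-enoate
Conditions: Ph3P=C(Me)CO2Et, CH2Cl2, rt → 40 °C
Reagents that add atoms: ethyl 2-(triphenylphosphoranylidene)propanoate CCOC(=O)C(C)=P(c1ccccc1)(c1ccccc1)c1ccccc1
Why: Wittig olefination with the α-methyl stabilised ylide gives the (E)-trisubstituted enoate (typically >95:5), which sets the alkene geometry of the target.

Step 15
Reactants: 18 ethyl (2E)-5-(furan-3-yl)-2-methylpent-2-enoate
Product: 19 (2E)-5-(furan-3-yl)-2-methylpent-2-en-1-ol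
Conditions: i-Bu2AlH (2.3 equiv), CH2Cl2, −78 °C
Reagents that add atoms: none
Why: 1,2-Reduction of the enoate with i-Bu2AlH gives the allylic alcohol without touching the alkene geometry.

Step 16
Reactants: 19 (2E)-5-(furan-3-yl)-2-methylpent-2-en-1-ol
Product: 21 3-[(3E)-5-chloro-4-methylpent-3-en-1-yl]furan, via allylic mesylate 20 (not isolated)
Conditions: MsCl, 2,4,6-collidine, LiCl, DMF, 0 °C
Reagents that add atoms: methanesulfonyl chloride CS(=O)(=O)Cl (mesyl group of 20); lithium chloride [Li+].[Cl-] (chlorine of 21)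
Why: Collington–Meyers chlorination: in-situ mesylation then SN2 displacement by chloride gives the primary allylic chloride without allylic transposition or E/Z erosion.

Step 17
Reactants: 21 3-[(3E)-5-chloro-4-methylpent-3-en-1-yl]furan; 13 2-[(2R,5R)-2-methyl-5-[(2S)-2-methyl-5-oxooxolan-2-yl]oxolan-2-yl]acetaldehyde
Product: 23 (5S)-5-[(2R,5R)-5-[(4E)-7-(furan-3-yl)-2-hydroxy-4-methylhept-4-en-1-yl]-5-methyloxolan-2-yl]-5-methyloxolan-2-one (both carbinol epimers), via allylbarium chloride 22 (not isolated)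
Conditions: BaI2, LiC12H10 (lithium biphenylide, 2 equiv per Ba), THF, rt; 21 (1.2 equiv), −78 °C, 30 min; 13 (1.0 equiv), −78 °C, 30 min; aq. NH4Cl, −78 °C
Reagents that add atoms: barium iodide [Ba+2].[I-].[I-] (its barium stands in 22 only; no reagent atom remains in 23)
Why: Carbonyl allylation with an allylbarium reagent (Yamamoto type): at −78 °C the allylbarium keeps its E geometry and attacks the aldehyde through its unsubstituted α-carbon, joining fragment A and fragment B; the new carbinol centre is left uncontrolled because it is oxidised next.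

Step 18
Reactants: 23 (5S)-5-[(2R,5R)-5-[(4E)-7-(furan-3-yl)-2-hydroxy-4-methylhept-4-en-1-yl]-5-methyloxolan-2-yl]-5-methyloxolan-2-one
Product: 24 (5S)-5-[(2R,5R)-5-[(4E)-7-(furan-3-yl)-4-methyl-2-oxohept-4-en-1-yl]-5-methyloxolan-2-yl]-5-methyloxolan-2-one
Conditions: Dess–Martin periodinane, NaHCO3, CH2Cl2, 0 °C
Reagents that add atoms: none
Why: Dess–Martin oxidation under buffered, non-basic conditions converts the homoallylic alcohol into the β,γ-unsaturated ketone without conjugating the alkene or disturbing the three stereocentres.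

**Compound list**

1 | geraniol, (2E)-3,7-dimethylocta-2,6-dien-1-ol | CC(C)=CCC/C(C)=C/CO | starting material
2 | [(2R,3R)-3-methyl-3-(4-methylpent-3-en-1-yl)oxiran-2-yl]methanol | OC[C@H]1O[C@]1(C)CCC=C(C)C | intermediate
3 | (3R)-3,7-dimethyloct-6-ene-1,3-diol | OCC[C@](C)(O)CCC=C(C)C | intermediate
4 | (3R)-1-[(tert-butyldiphenylsilyl)oxy]-3,7-dimethyloct-6-en-3-ol | CC(C)(C)[Si](c1ccccc1)(c1ccccc1)OCC[C@](C)(O)CCC=C(C)C | intermediate
5 | (2E,6R)-8-[(tert-butyldiphenylsilyl)oxy]-2,6-dimethyloct-2-ene-1,6-diol | CC(C)(C)[Si](c1ccccc1)(c1ccccc1)OCC[C@](C)(O)CC/C=C(\C)CO | intermediate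
6 | [(2S,3S)-3-[(3R)-5-[(tert-butyldiphenylsilyl)oxy]-3-hydroxy-3-methylpentyl]-2-methyloxiran-2-yl]methanol | CC(C)(C)[Si](c1ccccc1)(c1ccccc1)OCC[C@](C)(O)CC[C@@H]1O[C@@]1(C)CO | intermediate (not isolated)
7 | (2S)-2-[(2R,5R)-5-{2-[(tert-butyldiphenylsilyl)oxy]ethyl}-5-methyloxolan-2-yl]propane-1,2-diol | CC(C)(C)[Si](c1ccccc1)(c1ccccc1)OCC[C@@]1(C)CC[C@H]([C@@](C)(O)CO)O1 | intermediate
8 | (2R)-2-[(2R,5R)-5-{2-[(tert-butyldiphenylsilyl)oxy]ethyl}-5-methyloxolan-2-yl]-2-hydroxypropanal | CC(C)(C)[Si](c1ccccc1)(c1ccccc1)OCC[C@@]1(C)CC[C@H]([C@@](C)(O)C=O)O1 | intermediate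
9 | methyl (2E,4S)-4-[(2R,5R)-5-{2-[(tert-butyldiphenylsilyl)oxy]ethyl}-5-methyloxolan-2-yl]-4-hydroxypent-2-enoate | CC(C)(C)[Si](c1ccccc1)(c1ccccc1)OCC[C@@]1(C)CC[C@H]([C@@](C)(O)/C=C/C(=O)OC)O1 | intermediate
10 | methyl (4S)-4-[(2R,5R)-5-{2-[(tert-butyldiphenylsilyl)oxy]ethyl}-5-methyloxolan-2-yl]-4-hydroxypentanoate | CC(C)(C)[Si](c1ccccc1)(c1ccccc1)OCC[C@@]1(C)CC[C@H]([C@@](C)(O)CCC(=O)OC)O1 | intermediate (not isolated)
11 | (5S)-5-[(2R,5R)-5-{2-[(tert-butyldiphenylsilyl)oxy]ethyl}-5-methyloxolan-2-yl]-5-methyloxolan-2-one | CC(C)(C)[Si](c1ccccc1)(c1ccccc1)OCC[C@@]1(C)CC[C@H]([C@]2(C)CCC(=O)O2)O1 | intermediate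
12 | (5S)-5-[(2R,5R)-5-(2-hydroxyethyl)-5-methyloxolan-2-yl]-5-methyloxolan-2-one | OCC[C@@]1(C)CC[C@H]([C@]2(C)CCC(=O)O2)O1 | intermediate
13 | 2-[(2R,5R)-2-methyl-5-[(2S)-2-methyl-5-oxooxolan-2-yl]oxolan-2-yl]acetaldehyde | O=CC[C@@]1(C)CC[C@H]([C@]2(C)CCC(=O)O2)O1 | intermediate
14 | furan-3-carbaldehyde | O=Cc1ccoc1 | starting material
15 | methyl (2E)-3-(furan-3-yl)prop-2-enoate | COC(=O)/C=C/c1ccoc1 | intermediate
16 | methyl 3-(furan-3-yl)propanoate | COC(=O)CCc1ccoc1 | intermediate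
17 | 3-(furan-3-yl)propanal | O=CCCc1ccoc1 | intermediate
18 | ethyl (2E)-5-(furan-3-yl)-2-methylpent-2-enoate | CCOC(=O)/C(C)=C/CCc1ccoc1 | intermediate
19 | (2E)-5-(furan-3-yl)-2-methylpent-2-en-1-ol | OC/C(C)=C/CCc1ccoc1 | intermediate
20 | (2E)-5-(furan-3-yl)-2-methylpent-2-en-1-yl methanesulfonate | CS(=O)(=O)OC/C(C)=C/CCc1ccoc1 | intermediate (not isolated)
21 | 3-[(3E)-5-chloro-4-methylpent-3-en-1-yl]furan | ClC/C(C)=C/CCc1ccoc1 | intermediate
22 | [(2E)-5-(furan-3-yl)-2-methylpent-2-en-1-yl]barium chloride | Cl[Ba]C/C(C)=C/CCc1ccoc1 | intermediate (not isolated)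
23 | (5S)-5-[(2R,5R)-5-[(4E)-7-(furan-3-yl)-2-hydroxy-4-methylhept-4-en-1-yl]-5-methyloxolan-2-yl]-5-methyloxolan-2-one (both carbinol epimers) | C/C(=C\CCc1ccoc1)CC(O)C[C@@]1(C)CC[C@H]([C@]2(C)CCC(=O)O2)O1 | intermediate
24 | (5S)-5-[(2R,5R)-5-[(4E)-7-(furan-3-yl)-4-methyl-2-oxohept-4-en-1-yl]-5-methyloxolan-2-yl]-5-methyloxolan-2-one (CNP0156092.1) | C/C(=C\CCc1ccoc1)CC(=O)C[C@@]1(C)CC[C@H]([C@]2(C)CCC(=O)O2)O1 | target

**Step count and risks**

Total steps: 18 (steps 1–10 for fragment A, 11–16 for fragment B, 17–18 for coupling and oxidation). Longest linear sequence: 12 steps (1–10, 17, 18).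

The three steps most likely to fail:

First, step 17. The α-selectivity and E-retention of allylbarium reagents are well documented for γ-substituted cases but less so for this 2-methyl-substituted allyl unit, and excess reagent could attack the lactone. The fallback sets out from 21 and 13 and comes back to the route at 24, bypassing 23. Chloride 21 is treated with PhSO2Na in DMF to give 3-[(3E)-4-methyl-5-(phenylsulfonyl)pent-3-en-1-yl]furan F1. Its α-lithio derivative (n-BuLi, THF, −78 °C) adds to aldehyde 13 only through the sulfonyl-bearing carbon and does not touch the lactone, giving (5S)-5-[(2R,5R)-5-[(4E)-7-(furan-3-yl)-2-hydroxy-4-methyl-3-(phenylsulfonyl)hept-4-en-1-yl]-5-methyloxolan-2-yl]-5-methyloxolan-2-one F2 as a diastereomer mixture. Dess–Martin oxidation gives (5S)-5-[(2R,5R)-5-[(4E)-7-(furan-3-yl)-4-methyl-2-oxo-3-(phenylsulfonyl)hept-4-en-1-yl]-5-methyloxolan-2-yl]-5-methyloxolan-2-one F3. Reductive desulfonylation with SmI2 (THF/MeOH, −78 °C), with kinetic α-protonation of the dienolate, then delivers 24 directly.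

Second, step 4. Selenium dioxide oxidations of this kind usually stop near 50% yield and give some over-oxidised enal. The fallback sets out from 4 and comes back at 5. Ozonolysis of 4 (O3, CH2Cl2/MeOH, −78 °C; Me2S) gives (4R)-6-[(tert-butyldiphenylsilyl)oxy]-4-hydroxy-4-methylhexanal F4, present mainly as its lactol. Wittig reaction with Ph3P=C(Me)CO2Et (toluene, 80 °C) gives ethyl (2E,6R)-8-[(tert-butyldiphenylsilyl)oxy]-6-hydroxy-2,6-dimethyloct-2-enoate F5 with the E geometry set by the ylide. Reduction with i-Bu2AlH (CH2Cl2, −78 °C) gives 5.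

Third, step 5. Under acid, the tertiary hydroxyl could open the epoxide at its tertiary carbon (6-endo, oxane) instead of the secondary one (5-exo). The fallback sets out from 5 and comes back at 7, replacing the acid step by an alkoxide SN2 opening. The epoxidation is run alone and 6 is isolated. Its primary hydroxyl is silylated (TBSCl, imidazole, CH2Cl2) to give (3R)-1-[(tert-butyldiphenylsilyl)oxy]-5-[(2S,3S)-3-{[(tert-butyldimethylsilyl)oxy]methyl}-3-methyloxiran-2-yl]-3-methylpentan-3-ol F6. NaH in THF (0 °C → rt) makes the tertiary alkoxide, which can reach only the less hindered secondary epoxide carbon, giving with inversion (2S)-1-[(tert-butyldimethylsilyl)oxy]-2-[(2R,5R)-5-{2-[(tert-butyldiphenylsilyl)oxy]ethyl}-5-methyloxolan-2-yl]propan-2-ol F7. PPTS in MeOH removes the primary TBS ether selectively and gives 7.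

**Further compounds**

F1 | step 17 | 3-[(3E)-4-methyl-5-(phenylsulfonyl)pent-3-en-1-yl]furan | O=S(=O)(C/C(C)=C/CCc1ccoc1)c1ccccc1
F2 | step 17 | (5S)-5-[(2R,5R)-5-[(4E)-7-(furan-3-yl)-2-hydroxy-4-methyl-3-(phenylsulfonyl)hept-4-en-1-yl]-5-methyloxolan-2-yl]-5-methyloxolan-2-one | C/C(=C\CCc1ccoc1)C(S(=O)(=O)c1ccccc1)C(O)C[C@@]1(C)CC[C@H]([C@]2(C)CCC(=O)O2)O1
F3 | step 17 | (5S)-5-[(2R,5R)-5-[(4E)-7-(furan-3-yl)-4-methyl-2-oxo-3-(phenylsulfonyl)hept-4-en-1-yl]-5-methyloxolan-2-yl]-5-methyloxolan-2-one | C/C(=C\CCc1ccoc1)C(S(=O)(=O)c1ccccc1)C(=O)C[C@@]1(C)CC[C@H]([C@]2(C)CCC(=O)O2)O1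
F4 | step 4 | (4R)-6-[(tert-butyldiphenylsilyl)oxy]-4-hydroxy-4-methylhexanal | CC(C)(C)[Si](c1ccccc1)(c1ccccc1)OCC[C@](C)(O)CCC=O
F5 | step 4 | ethyl (2E,6R)-8-[(tert-butyldiphenylsilyl)oxy]-6-hydroxy-2,6-dimethyloct-2-enoate | CC(C)(C)[Si](c1ccccc1)(c1ccccc1)OCC[C@](C)(O)CC/C=C(\C)C(=O)OCC
F6 | step 5 | (3R)-1-[(tert-butyldiphenylsilyl)oxy]-5-[(2S,3S)-3-{[(tert-butyldimethylsilyl)oxy]methyl}-3-methyloxiran-2-yl]-3-methylpentan-3-ol | CC(C)(C)[Si](c1ccccc1)(c1ccccc1)OCC[C@](C)(O)CC[C@@H]1O[C@@]1(C)CO[Si](C)(C)C(C)(C)C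
F7 | step 5 | (2S)-1-[(tert-butyldimethylsilyl)oxy]-2-[(2R,5R)-5-{2-[(tert-butyldiphenylsilyl)oxy]ethyl}-5-methyloxolan-2-yl]propan-2-ol | CC(C)(C)[Si](c1ccccc1)(c1ccccc1)OCC[C@@]1(C)CC[C@H]([C@@](C)(O)CO[Si](C)(C)C(C)(C)C)O1
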